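(The constants were set for the occasion; the flask was simulated.)

Amounts come first: every set-up receives the same charge, and the set-ups differ in when it enters.

| flask | starting material | partner | free catalyst | impurity | time | remark |
|---|---|---|---|---|---|---|
| delta | 10 mM | 12.0 mM (fed, over 64.0 s) | 20 µM | 2.0 µM | 80 s | a stirred flask in which partner is dosed at a steady rate over 64.0 s without added volume, worked up at 80 s |
| gamma | 10 mM (fed, over 64.0 s) | 12.0 mM | 20 µM | 2.0 µM | 80 s | a stirred flask in which starting material is dosed at a steady rate over 64.0 s without added volume, worked up at 80 s |
| theta | 10 mM | 12.0 mM | 20 µM | 2.0 µM |  | one stirred flow tank at steady state, fed with the mixture as stated, mean residence time 80 s |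
| alpha | 10 mM | 12.0 mM | 20 µM | 2.0 µM | 80 s | a closed flask charged with all of it at once and left for 80 s |

    starting material ⇌ dormant form (K1 = 15, k1 = 0.026 s⁻¹)
    free catalyst + impurity → spent catalyst (k2 = 1.2 × 10⁷ M⁻¹ s⁻¹)
    partner + free catalyst → catalyst intermediate A (k3 = 61000 M⁻¹ s⁻¹)
    catalyst intermediate A → released group + catalyst intermediate B (k4 = 40 s⁻¹)
    starting material + catalyst intermediate B ⇌ catalyst intermediate C (K5 = 860 M⁻¹, k5 = 9000 M⁻¹ s⁻¹)
    catalyst intermediate D → free catalyst + product (k6 = 1900 s⁻¹)
    catalyst intermediate C → catalyst intermediate D (k7 = 16 s⁻¹)

1. order of the set-ups by the amount of product at the outlet or at the end, in percent of the starting material put in, highest first (delta / gamma / theta / alpha)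
2. amount of product at the outlet or at the end, in percent of the starting material put in, delta
3. amount of product at the outlet or at the end, in percent of the starting material put in, gamma
4. amount of product at the outlet or at the end, in percent of the starting material put in, theta
5. amount of product at the outlet or at the end, in percent of the starting material put in, alpha

This ledger, reckoned by hand before any run, follows starting material. It is the limiting reagent, because 10 mM stands against 12.0 mM of partner, one of each per turn.

1. One turn of the catalyst, with starting material plentiful, takes the sum of its waits, 0.0894 s. The working catalyst is counted as the charge less the impurity, 18.0 µM.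

2. Let s be the free fraction of the charge. The leak to dormant form removes s per unit of leak time. The round removes v·s/(m+s). Here v is the ceiling rate of the working catalyst divided by the leak rate of the whole charge, 0.774. The Michaelis constant as a fraction of the charge is m, 0.206.

3. The share reaching product at s is v/(v+m+s), so time cancels. Integrating over the charge gives y = v·ln((1+v+m)/(v+m)). The return from dormant form is left out, being slower than the leak.

4. Alpha: the exits at the ceiling need about 21.7 s, less than 80 s, so the charge is counted as finished. Product takes 54.5%, and the dormant form takes the remainder, 45.6%. The books close.

5. Delta: partner arrives at 0.721 in the same units, above the round's rate at the full charge, 0.642, so in this reckoning partner builds up and v stays in the formula. The dose needs 0.978 s to bring partner to the level at which its wait equals one turn. That time is counted as leak with no round, which leaves a fraction 0.975 of the charge to start the integral. Product takes 53.5%.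

6. Gamma: the dose, 0.601, holds s where dose equals both exits, at 0.210. The leak takes s divided by the dose, so product takes 65.1%.

7. Theta: the same balance with outflow, at 0.481 in these units, holds s at 0.126. Product takes 61.2%.

The ledger's order is gamma > theta > alpha > delta.

The forecast reads gamma > theta > alpha > delta, with 54% for delta, 65% for gamma, 62.5% for theta and 58% for alpha, on the ground that “Keeping free starting material low favours product”. Its order is the ledger's, and its alpha figure is higher than the ledger's.

The simulation gives gamma > theta > alpha > delta: 53.6% for delta, 65.3% for gamma, 62.6% for theta and 57.4% for alpha. The forecast is right on the order and on each figure, within its margin.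

A neighbour of delta holds 0.0080 mM of free catalyst, with the impurity unchanged. The ratio v falls to 0.258, and the delta formula with the same starting fraction gives 29.2% product. The simulated neighbour holds 27.7% product and 6.13% starting material, with dormant form at 66.2% after 80.0 s.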